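**Assumption:** the SMILES defines no configuration at the hindered N1'–C4 axis, so the target is taken as the mixture of both axial forms and no step controls the axis.

**Check of the structures:** with furan O1→O7, C2→C4, C3→C5, C4→C6, C5→C7 and pyrrole C2→C7a, C3→C3a, compounds 3, 5 and 8 agree with each other and with the target. No structure needed correction.

## Structural features

The target is a biindole joined through an N–C bond. Indole A is a 1H-indole with Br at C3 and C5, OMe at C7 and, at C4, the nitrogen N1' of indole B, which is a 2,5-dibromoindole. There is no stereocentre. The N1'–C4 axis is flanked by C5–Br, by the C3a/C3–Br peri region and by C2'–Br, so rotation about it should be slow. The fragile parts are the 3-bromo NH-indole of ring A (acid-sensitive and a donor of electrophilic bromine), the C2'–Br bond, and the four C–Br bonds as a set, which exclude organolithium reagents, dissolving metals and zerovalent palladium late in the route. The real difficulty is the benzene ring of indole A: only C6 carries hydrogen, and the C4–N1' bond sits between two ortho substituents, so a late N-arylation at C4 would be hindered and would have to discriminate among several C–Br bonds. A second difficulty is telling C3 of indole A from C3' of indole B when the last bromine is introduced. The key step uses the fact that O at C7 and N1' at C4 are para, with Br at C5 next to the nitrogen. This is the O1 / C2–N / C3–Br pattern of a 2-amido-3-bromofuran, whose C2 and C5 become C4 and C7, while the C3a–C7a bond is the C3–C2 bond of a pyrrole.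

## Logic of the disconnections

**13 ⇒ 11 (through 12).** The C3–Br bond of indole A is cut first. A 3-bromo NH-indole tolerates neither acid nor excess electrophile, so it should be made last. The forward step must choose C3 over C3'; it is therefore run on the anion 12, in which only ring A is activated.

**11 ⇒ 10.** The N1–S bond is cut. The sulfonyl group is needed earlier to make the pyrrole a dienophile and to keep indole A inert while ring B is aromatized. Its removal must leave three C–Br bonds and the aryl methyl ether intact, which calls for a nucleophile at sulfur and not a reducing metal.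

**10 ⇒ 9.** The C2'–Br bond and the C2'=C3' unsaturation are traced back to a lactam (C2'=O, C3'H2). A lactam nitrogen is a far better donor toward an attached diene than an indole nitrogen, and the lactam comes in one piece from 1. The forward step is a deoxybromination on a hindered N-aryl lactam that must spare the OMe and N-sulfonyl groups.

**9 ⇒ 8.** The O–CH3 bond is cut, because the oxygen at C7 appears as a free phenol in the ring synthesis. The methylation must take O–H and leave the acidic C3'H2 alone.

**8 ⇒ 3 + 5 (through 7 and 6).** The C7–C7a and C4–C3a bonds are cut, which takes apart the benzene ring of indole A. This is the largest simplification: a nearly fully substituted benzene becomes two simple five-membered heterocycles, and N, Br and O are placed by the ring synthesis itself. The crowded C4–N1' bond is thereby moved back to an unhindered furan carbon. The forward step needs one orientation of diene and dienophile, reaction at the nitro-bearing double bond only, and aromatization that outruns cycloreversion.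

**3 ⇒ 1 + 2.** The bond between the lactam nitrogen and furan C2 (the later N1'–C4 bond) is cut. Both pieces are commercial. The coupling must occur at C2–Br of 2 in preference to its C3–Br and to the aryl bromide of 1, and at nitrogen, not at C3', of 1.

**5 ⇒ 4.** The N–S bond is cut. Sulfonylation of 4 is simple and turns an electron-rich pyrrole into an electron-poor 2π component.

## Other disconnections considered

**Alternative 1:** The cut is N1–C7a of indole A. In the forward direction the azidocinnamate A2 is heated; it loses N2, and the vinyl nitrene (or its azirine) inserts into the only free ortho C–H bond to give the indole-2-carboxylate A1.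
- In favour: the closure is a known reaction and has no regiochemical question, since only one ortho position carries hydrogen. On mechanistic certainty it is better than the chosen key step. The C4–N1' bond could be made by SNAr on a fluoroarene activated by the ortho formyl group, which is also sound.
- Against: A1 carries an ester that the target lacks, so hydrolysis and decarboxylation follow. Decarboxylation of indole-2-carboxylic acids normally needs copper and temperatures near 200 °C, where the C–Br bonds (C2'–Br most of all) are at risk. The condensation leading to A2 uses a benzaldehyde with a bulky ortho substituent, and an organic azide is heated.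
- Comparison: the final C3 bromination meets the same site-selectivity problem as in the chosen plan, so the two are equal there. On step economy it is worse: arene preparation, SNAr, formation of indole B, condensation, thermolysis, hydrolysis, decarboxylation and bromination come to at least eight steps, against seven.

**Alternative 2:** The cuts are N1–C2 and C3–Br of indole A together. In the forward direction CuBr2 (divalent copper) activates the silylalkyne of the sulfonamide A4; the nitrogen attacks, and the C3–copper intermediate is converted into C3–Br, giving A3.
- In favour: ring closure and the C3 bromine come in one operation, and the bromine can only go to C3. On this point it is better than the chosen plan, whose last step must discriminate two indole C3 positions.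
- Against: CuBr2 is also a classical reagent for alpha-bromination of enolizable carbonyl compounds, so the lactam C3'H2 of A4 and A3 is exposed. A4 is a hexasubstituted benzene whose alkyne must be introduced between two ortho substituents with zerovalent palladium in the presence of two C–Br bonds. After A3, the silyl and methanesulfonyl groups must be removed (the latter under forcing conditions), and the lactam must be converted into the bromoindole with a 3-bromoindole already present.
- Comparison: mechanistically the key step is known chemistry and the chosen one is not, but the route to A4 is long and linear. The total should exceed ten steps.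

**Alternative 3:** The cut is C3'–C3a' of ring B. In the forward direction dilauroyl peroxide turns the xanthate A6 into an alpha-amide radical, which adds to the ortho carbon of the 4-bromophenyl ring; oxidation of the cyclohexadienyl radical gives the lactam A5.
- In favour: the hindered N-aryl lactam is built without a metal-mediated C–N coupling at a crowded carbon. Aryl bromides are inert to the radical conditions, and the N/Br/OMe pattern comes from ordinary aromatic substitution. Each step is known, which is an advantage over the chosen key step.
- Against: A6 offers the radical two aryl rings, and the nitro-substituted ring has a free ortho carbon. Nitroarenes also retard radical chains, and the peroxide is needed in stoichiometric amount. A5 still lacks the pyrrole ring of indole A, which would be added after lactam deoxybromination by reaction of the nitro group with a vinyl Grignard reagent, a step of modest efficiency.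
- Comparison: the end game (C3 bromination) is the same, so equal. The step count (diarylamine, acylation, xanthate, cyclization, deoxybromination, indole formation, bromination) is about eight, one more than the chosen plan. The chosen plan is shorter and more convergent but carries the greater mechanistic risk.

Key step: step 3

## Route

Step 1
Reactants: 1 5-bromoindolin-2-one; 2 2,3-dibromofuran
Product: 3 5-bromo-1-(3-bromofuran-2-yl)indolin-2-one
Conditions: 2 (3 equiv), CuI (10 mol%), N,N'-dimethylethylenediamine (20 mol%), K2CO3 (2 equiv), 1,4-dioxane, 90 °C, Ar
Reagents that add atoms: none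
Why: Goldberg-type amidation with CuI and a diamine; the furan C2–Br bond, alpha to oxygen, should react with monovalent copper ahead of the furan C3–Br bond and the electron-rich aryl bromide of 1, the diamine–copper system arylates oxindoles at nitrogen and not at C3, and the excess of 2 suppresses double amidation and self-coupling of 1.

Step 2
Reactants: 4 3-nitro-1H-pyrrole
Product: 5 3-nitro-1-tosyl-1H-pyrrole
Conditions: TsCl, Et3N, DMAP (cat.), CH2Cl2, 0 °C → rt
Reagents that add atoms: p-toluenesulfonyl chloride, Cc1ccc(cc1)S(Cl)(=O)=O
Why: N-sulfonylation of an NH pyrrole acidified by the nitro group; the sulfonyl group withdraws the nitrogen lone pair and makes the nitro-substituted C2=C3 bond an electron-poor dienophile.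

Step 3
Reactants: 3 5-bromo-1-(3-bromofuran-2-yl)indolin-2-one; 5 3-nitro-1-tosyl-1H-pyrrole
Product: 8 5-bromo-4-(5-bromo-2-oxoindolin-1-yl)-1-tosyl-1H-indol-7-ol, via nitro cycloadduct 6 (not isolated), via oxygen-bridged dihydroindole 7 (not isolated)
Conditions: 5 (1.5 equiv), NaHCO3 (2 equiv), PhMe, sealed tube, 120 °C, Ar
Reagents that add atoms: none
Why: Proposed new method: an intermolecular normal-demand Diels–Alder reaction in which the furan of 3, its HOMO raised by the lactam nitrogen on C2, adds as the diene across the nitro-activated C2=C3 bond of 5 in an asynchronous [4+2] process that joins furan C5 to pyrrole C2 (the C7–C7a bond) and furan C2 to pyrrole C3 (the C4–C3a bond) to give the bridged adduct 6. The benzene ring of indole A is thus closed by a two-component cycloaddition that makes both carbon–carbon bonds in one operation, not by cyclization of a tethered chain. Stepwise loss of HNO2 (ionization of the allylic C3a–NO2 bond assisted by the N1–C2=C3 enamide unit, then loss of the C7a proton) restores the pyrrole in 7; the strained C4–O bond then ionizes with help from the lactam nitrogen and loss of the C7 proton gives the phenol 8, so cycloreversion of 6 is outrun by two irreversible aromatizations. The closest known reaction types are Diels–Alder reactions of 2-amidofurans whose oxygen bridge opens to aminophenol-type arenes, and 3-nitro-1-sulfonylpyrroles acting as dienophiles that rearomatize by extrusion of HNO2; their combination in one step has not been shown. All sp3 centres of 6 and 7 are destroyed, so endo/exo and facial selectivity do not matter and 8 has no stereocentre. The step needs one orientation and one reacting double bond: the largest HOMO coefficient of the amidofuran lies on C5 and the largest LUMO coefficient of the nitroalkene unit on pyrrole C2 (beta to the nitro group), which pairs the oxygen-bearing furan C5 with the carbon next to the pyrrole nitrogen, and the unactivated C4=C5 bond of 5 is not a competent dienophile. The bridge can only open at C4, where the nitrogen stabilizes the cation, and only C7 carries the hydrogen needed for aromatization, so the hydroxyl ends at C7, para to nitrogen, with the former furan C3 bromine at C5. NaHCO3 traps HNO2 as nitrite so that it cannot nitrosate the lactam methylene or the phenol.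

Step 4
Reactants: 8 5-bromo-4-(5-bromo-2-oxoindolin-1-yl)-1-tosyl-1H-indol-7-ol
Product: 9 5-bromo-1-(5-bromo-7-methoxy-1-tosyl-1H-indol-4-yl)indolin-2-one
Conditions: MeOH, PPh3, DIAD, THF, 0 °C → rt
Reagents that add atoms: methanol, CO
Why: Mitsunobu etherification; the phenol (pKa about 10) is the only group acidic enough to protonate the betaine and is then methylated by the methoxyphosphonium ion, whereas the lactam C3'H2, which a base/MeI protocol could C-methylate, is untouched under these neutral conditions.

Step 5
Reactants: 9 5-bromo-1-(5-bromo-7-methoxy-1-tosyl-1H-indol-4-yl)indolin-2-one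
Product: 10 5-bromo-4-(2,5-dibromo-1H-indol-1-yl)-7-methoxy-1-tosyl-1H-indole
Conditions: POBr3 (3 equiv), imidazole (1.2 equiv), ClCH2CH2Cl, 80 °C; then ice-water
Reagents that add atoms: phosphorus oxybromide (POBr3), O=P(Br)(Br)Br
Why: Deoxybromination of an N-substituted oxindole with POBr3: O-phosphorylation of the lactam, addition–elimination of bromide at C2' and loss of a C3' proton give the aromatic 2-bromoindole; the N-tosyl group keeps indole A inert to the acidic electrophilic medium and imidazole buffers HBr so that the aryl methyl ether survives.

Step 6
Reactants: 10 5-bromo-4-(2,5-dibromo-1H-indol-1-yl)-7-methoxy-1-tosyl-1H-indole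
Product: 11 5-bromo-4-(2,5-dibromo-1H-indol-1-yl)-7-methoxy-1H-indole
Conditions: Bu4NF (1 M in THF, 3 equiv), THF, 65 °C; then H2O
Reagents that add atoms: none
Why: Cleavage of an N-sulfonylindole by fluoride attack at sulfur; the indolide leaving group is stabilized by the 5-bromo and 4-indolyl substituents, no alkylating by-product arises (methoxide-based cleavage would give methyl tosylate, which can N-methylate), and aryl and heteroaryl bromides are inert to fluoride.

Step 7
Reactants: 11 5-bromo-4-(2,5-dibromo-1H-indol-1-yl)-7-methoxy-1H-indole
Product: 13 3,5-dibromo-4-(2,5-dibromo-1H-indol-1-yl)-7-methoxy-1H-indole, via sodium indol-1-ide 12 (not isolated)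
Conditions: NaH (1.05 equiv), THF, 0 °C; then NBS (1.0 equiv), −78 → 0 °C; then H2O
Reagents that add atoms: N-bromosuccinimide, O=C1CCC(=O)N1Br
Why: Electrophilic halogenation of an indolyl anion at C3, the same reaction type as the usual base/halogen 3-halogenation of NH indoles; deprotonation of the only N–H makes C3 of indole A far more nucleophilic than the neutral C3' of indole B, which two bromines deactivate, so one equivalent of NBS at low temperature should be consumed at C3 alone, and the acid-sensitive 3-bromoindole is made last and never meets acid.

## Compound list

1 | 5-bromoindolin-2-one | O=C1Cc2cc(Br)ccc2N1 | starting material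
2 | 2,3-dibromofuran | Brc1ccoc1Br | starting material
3 | 5-bromo-1-(3-bromofuran-2-yl)indolin-2-one | O=C1Cc2cc(Br)ccc2N1c1occc1Br | intermediate
4 | 3-nitro-1H-pyrrole | O=[N+]([O-])c1cc[nH]c1 | starting material
5 | 3-nitro-1-tosyl-1H-pyrrole | Cc1ccc(S(=O)(=O)n2ccc([N+](=O)[O-])c2)cc1 | intermediate
6 | 5-bromo-1-(5-bromo-3a-nitro-1-tosyl-1,3a,7,7a-tetrahydro-4H-4,7-epoxyindol-4-yl)indolin-2-one (racemic, endo/exo mixture, configuration not defined) | Cc1ccc(cc1)S(=O)(=O)N1C=CC2([N+](=O)[O-])C1C1OC2(N2C(=O)Cc3cc(Br)ccc32)C(Br)=C1 | intermediate (not isolated)
7 | 5-bromo-1-(5-bromo-1-tosyl-1,7-dihydro-4H-4,7-epoxyindol-4-yl)indolin-2-one (racemic) | Cc1ccc(cc1)S(=O)(=O)n1ccc2c1C1OC2(N2C(=O)Cc3cc(Br)ccc32)C(Br)=C1 | intermediate (not isolated)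
8 | 5-bromo-4-(5-bromo-2-oxoindolin-1-yl)-1-tosyl-1H-indol-7-ol | Cc1ccc(S(=O)(=O)n2ccc3c(N4C(=O)Cc5cc(Br)ccc54)c(Br)cc(O)c32)cc1 | intermediate
9 | 5-bromo-1-(5-bromo-7-methoxy-1-tosyl-1H-indol-4-yl)indolin-2-one | COc1cc(Br)c(N2C(=O)Cc3cc(Br)ccc32)c2ccn(S(=O)(=O)c3ccc(C)cc3)c12 | intermediate
10 | 5-bromo-4-(2,5-dibromo-1H-indol-1-yl)-7-methoxy-1-tosyl-1H-indole | COc1cc(Br)c(-n2c(Br)cc3cc(Br)ccc32)c2ccn(S(=O)(=O)c3ccc(C)cc3)c12 | intermediate
11 | 5-bromo-4-(2,5-dibromo-1H-indol-1-yl)-7-methoxy-1H-indole | COc1cc(Br)c(-n2c(Br)cc3cc(Br)ccc32)c2cc[nH]c12 | intermediate
12 | sodium 5-bromo-4-(2,5-dibromo-1H-indol-1-yl)-7-methoxyindol-1-ide | COc1cc(Br)c(-n2c(Br)cc3cc(Br)ccc32)c2cc[n-]c12.[Na+] | intermediate (not isolated)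
13 | 3,5-dibromo-4-(2,5-dibromo-1H-indol-1-yl)-7-methoxy-1H-indole | COc1cc(Br)c(-n2c(Br)cc3cc(Br)ccc32)c2c(Br)c[nH]c12 | target

## Step count and least certain steps

Total step count: 7. Longest linear sequence: 6 steps (steps 1, 3, 4, 5, 6, 7); step 2 runs in parallel.

**Step 3 (key step, proposed new method).**
- What may go wrong: the diene may be too unreactive, because the lactam nitrogen shares its lone pair with the carbonyl and the benzo ring and the C3 bromine withdraws electrons. The temperature then needed invites thermal decomposition of the amidofuran. The nitroalkene unit may also react as a heterodiene with the furan C4=C5 bond, the adduct may revert faster than it loses HNO2, or liberated HNO2 may nitrosate the lactam methylene if trapping is incomplete.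
- Fallback (known chemistry): it sets out from 1 and returns to the route at 11. Commercial 4-methoxy-3-nitroaniline F1 is brominated ortho to the amino group (NBS, MeCN) to 2-bromo-4-methoxy-5-nitroaniline F2. Diazotization (NaNO2, H2SO4) and treatment with KI in a Sandmeyer-type iodination give 1-bromo-2-iodo-5-methoxy-4-nitrobenzene F3. Goldberg coupling of 1 with F3 (CuI, diamine, K2CO3; the C–I bond should react ahead of every C–Br bond) gives 5-bromo-1-(2-bromo-4-methoxy-5-nitrophenyl)indolin-2-one F4, which is the same compound as A5. POBr3 and imidazole convert it into 2,5-dibromo-1-(2-bromo-4-methoxy-5-nitrophenyl)-1H-indole F5. A Bartoli indole synthesis (vinylmagnesium bromide, 3 equiv, THF, −40 °C) then gives 11: the ortho methoxy group serves as the required ortho substituent and the free ortho carbon becomes C3a. Compounds 8, 9 and 10 are bypassed.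

**Step 1.**
- What may go wrong: copper may insert into the aryl C–Br bond of 1 or of the product, leading to oligomers. A second amidation may occur at furan C3, or the electron-rich product may be degraded oxidatively under the coupling conditions.
- Fallback: it sets out from 1 and returns at 3. Commercial 3-bromofuran F6 is deprotonated at C2 with LiN(i-Pr)2 at −78 °C and quenched with I2 to give 3-bromo-2-iodofuran F7. Coupling of 1 with F7 under CuI/diamine catalysis at 40–60 °C should involve only the C–I bond, which separates the reacting halogen from all three bromines by reactivity and not by statistics.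

**Step 7.**
- What may go wrong: site selectivity may be lost through bromination at C3' of indole B, through double bromination, or through N-bromination followed by intermolecular bromine transfer.
- Fallback: it sets out from 9 and returns at 13, with the order of events changed so that the bromine enters while ring B is still a lactam. Bu4NF removes the tosyl group of 9 to give 5-bromo-1-(5-bromo-7-methoxy-1H-indol-4-yl)indolin-2-one F8. NBS in DMF at 0 °C should brominate the only electron-rich pyrrole position to give 5-bromo-1-(3,5-dibromo-7-methoxy-1H-indol-4-yl)indolin-2-one F9. POBr3 with excess imidazole then gives 13. The cost is that a 3-bromo NH-indole is exposed to the deoxybromination medium, which is why this order is not the first choice.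

**Step 5.**
- What may go wrong: activation of the hindered lactam may be incomplete, the activated lactam may condense with C3' of bromoindole already formed, or HBr may cleave the ether.
- Fallback: it sets out from 9 and returns at 10. Vilsmeier–Haack bromoformylation (POBr3, DMF, CHCl3) uses a stronger activator and caps C3', and should give 2,5-dibromo-1-(5-bromo-7-methoxy-1-tosyl-1H-indol-4-yl)-1H-indole-3-carbaldehyde F10. Pinnick oxidation (NaClO2, NaH2PO4, 2-methyl-2-butene) gives 2,5-dibromo-1-(5-bromo-7-methoxy-1-tosyl-1H-indol-4-yl)-1H-indole-3-carboxylic acid F11. Protodecarboxylation in warm acetic acid, through the C3'-protonated indolenine, then gives 10.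

## Further compounds

F1 | step 3 | 4-methoxy-3-nitroaniline | COc1ccc(N)cc1[N+](=O)[O-]
F2 | step 3 | 2-bromo-4-methoxy-5-nitroaniline | COc1cc(Br)c(N)cc1[N+](=O)[O-]
F3 | step 3 | 1-bromo-2-iodo-5-methoxy-4-nitrobenzene | COc1cc(Br)c(I)cc1[N+](=O)[O-]
F4 | step 3 | 5-bromo-1-(2-bromo-4-methoxy-5-nitrophenyl)indolin-2-one | COc1cc(Br)c(N2C(=O)Cc3cc(Br)ccc32)cc1[N+](=O)[O-]
F5 | step 3 | 2,5-dibromo-1-(2-bromo-4-methoxy-5-nitrophenyl)-1H-indole | COc1cc(Br)c(-n2c(Br)cc3cc(Br)ccc32)cc1[N+](=O)[O-]
F6 | step 1 | 3-bromofuran | Brc1ccoc1
F7 | step 1 | 3-bromo-2-iodofuran | Brc1ccoc1I
F8 | step 7 | 5-bromo-1-(5-bromo-7-methoxy-1H-indol-4-yl)indolin-2-one | COc1cc(Br)c(N2C(=O)Cc3cc(Br)ccc32)c2cc[nH]c12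
F9 | step 7 | 5-bromo-1-(3,5-dibromo-7-methoxy-1H-indol-4-yl)indolin-2-one | COc1cc(Br)c(N2C(=O)Cc3cc(Br)ccc32)c2c(Br)c[nH]c12
F10 | step 5 | 2,5-dibromo-1-(5-bromo-7-methoxy-1-tosyl-1H-indol-4-yl)-1H-indole-3-carbaldehyde | COc1cc(Br)c(-n2c(Br)c(C=O)c3cc(Br)ccc32)c2ccn(S(=O)(=O)c3ccc(C)cc3)c12
F11 | step 5 | 2,5-dibromo-1-(5-bromo-7-methoxy-1-tosyl-1H-indol-4-yl)-1H-indole-3-carboxylic acid | COc1cc(Br)c(-n2c(Br)c(C(=O)O)c3cc(Br)ccc32)c2ccn(S(=O)(=O)c3ccc(C)cc3)c12
A1 | alternative 1 | methyl 5-bromo-4-(2,5-dibromo-1H-indol-1-yl)-7-methoxy-1H-indole-2-carboxylate | COC(=O)c1cc2c(-n3c(Br)cc4cc(Br)ccc43)c(Br)cc(OC)c2[nH]1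
A2 | alternative 1 | methyl (Z)-2-azido-3-[3-bromo-2-(2,5-dibromo-1H-indol-1-yl)-5-methoxyphenyl]acrylate | COC(=O)/C(N=[N+]=[N-])=C/c1cc(OC)cc(Br)c1-n1c(Br)cc2cc(Br)ccc21
A3 | alternative 2 | 5-bromo-1-[3,5-dibromo-7-methoxy-1-(methylsulfonyl)-2-(trimethylsilyl)-1H-indol-4-yl]indolin-2-one | COc1cc(Br)c(N2C(=O)Cc3cc(Br)ccc32)c2c(Br)c([Si](C)(C)C)n(S(C)(=O)=O)c12
A4 | alternative 2 | N-{4-bromo-3-(5-bromo-2-oxoindolin-1-yl)-6-methoxy-2-[(trimethylsilyl)ethynyl]phenyl}methanesulfonamide | COc1cc(Br)c(N2C(=O)Cc3cc(Br)ccc32)c(C#C[Si](C)(C)C)c1NS(C)(=O)=O
A5 | alternative 3 | 5-bromo-1-(2-bromo-4-methoxy-5-nitrophenyl)indolin-2-one | COc1cc(Br)c(N2C(=O)Cc3cc(Br)ccc32)cc1[N+](=O)[O-]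
A6 | alternative 3 | S-{2-[(2-bromo-4-methoxy-5-nitrophenyl)(4-bromophenyl)amino]-2-oxoethyl} O-ethyl carbonodithioate | CCOC(=S)SCC(=O)N(c1ccc(Br)cc1)c1cc([N+](=O)[O-])c(OC)cc1Br
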